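## Analysis of the target

CNP0348176.1 is a linear pentacycle. Ring A is a cyclohexene that holds the only stereocentre, a quaternary carbon bearing methyl, a ring A CH2, a ring A sp2 carbon and the aryl group; it is (S). Ring B is a seven-membered dienol lactone whose enol C=C is exocyclic to ring A and conjugated with the ring A C(CH3)=CH unit. Ring C is a benzene ring, ring D a 1,4-quinone, and ring E a 3,4-dihydro-2H-1,4-thiazine 1,1-dioxide fused to the quinone C=C bond. With one stereocentre only absolute configuration has to be controlled, and the centre has no hydrogen, so it cannot epimerise once set. The sensitive groups are the enol ester (an acyl donor, open to hydrolysis and aminolysis), the quinone (electrophile and oxidant) and the acidic vinylogous sulfonamide N–H. The hard points are the crowded benzylic quaternary carbon (between an ortho carboxyl and the ring A carbon that carries the enol carbon), the seven-membered enol lactone, and the placement of S and N on ring E. Sulfur sits on the quinone carbon next to the carbonyl that is para to the aryl carbon bearing the quaternary centre. The strategy rests on ring C: two adjacent carbons carry the lactone carbonyl and the quaternary carbon, two are shared with ring D, and the remaining two are CH groups para to each other. These six carbons map onto a two-carbon ynoate and a constitutionally symmetric 1,7-diyne whose tether supplies the other four carbons of ring D.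

## Retrosynthetic reasoning

Ring E. The C–S and C–N bonds that join ring E to the quinone are cut first, giving quinone 25 and hypotaurine 26. Ring E is the only part that is not carbon skeleton, and sulfinate addition followed by amine closure on a quinone is the direct way to make it. It is placed last so that the lactone ester, an acceptor para to one quinone carbonyl, can bias where sulfur adds.

Ring B. In 25 the acyl–oxygen bond of the enol lactone is cut and the dienol is read as the γ-enolised form of a conjugated aldehyde, giving acid–enal 23. One dehydrative step then forms ring B and the ring A diene from a stable enal. The forward reaction must acylate the aldehyde oxygen through a seven-membered transition state and lose the ring proton, not a methyl proton.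

Oxidation level. The quinone of 23 is traced to a tetralin-1,4-diol and the enal to a primary allylic alcohol, giving triol acid 20 and its fully silylated form 19. One fluoride treatment frees all four groups and one oxidant then sets the quinone and the enal together. The enal is not carried through the arene-forming step, because a free 4-alkynal is a substrate for rhodium-catalysed hydroacylation.

Ring C (key disconnection). Three aromatic C–C bonds of 19 are cut: the bond between the two fusion carbons and the two bonds from each aromatic CH to the ester-bearing and the quaternary-carbon-bearing carbons. This gives ynoate 14 and diyne 18. The cut is made here because it removes ring C and the carbocycle of ring D at once, leaves the stereocentre as a spectator, and has no regiochemical question since 18 is symmetric.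

Diyne. 18 is the bis-silyl ether of diol 17, which arises from double ethynyl addition to succinaldehyde 16, itself released from acetal 15.

Ynoate. The ester carbon of 14 is removed (acetylide acylation), giving alkyne 12. Its silyloxymethyl group goes back through alcohol 11 to ester 10, and the ester C–C bond is cut to enol triflate 9 (alkoxycarbonylation). This puts the one-carbon unit on the carbon next to the quaternary centre with the tetrasubstituted alkene in place.

Enol triflate. 9 comes from enolate 8, made regiospecifically by conjugate reduction of enone 7. The enone comes from allylic alcohol 6 and its silyl ether 5, and the alkyne of 5 from aldehyde 4 by one-carbon homologation.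

Ring A. The two ring bonds of 4 that flank the new alkene are cut in a Diels–Alder sense, giving silyloxydiene 2 and methacrolein 3. This is where the quaternary stereocentre is set, on the simplest 2-substituted acrolein. Diene 2 comes from enal 1.

## Alternatives that were turned down

Alternative 1: The aryl–quaternary-carbon bond is cut, with ring B present as an ester tether and ring A as a phenol. In the forward step aryl bromide A2, (3-hydroxy-2,6-dimethylphenyl)methyl 3-bromo-5,8-dimethoxynaphthalene-2-carboxylate, adds oxidatively to zerovalent palladium (Pd2(dba)3, chiral biaryl monophosphine, K2CO3). The phenoxide attacks through its para carbon and reductive elimination gives dienone lactone A1, so the quaternary carbon and the seven-membered ring form together.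
- For: the precursors are flat and achiral, the arene is bought and not built, and stereocentre and ring B come from one catalytic step. On step count to the skeleton this plan is the stronger one.
- Against: the ring that closes is seven-membered through an ester, which prefers the conformation that holds the two arenes apart. Para C-arylation has to beat O-arylation and loss of bromide, and enantiocontrol for such a fused medium ring is an open question.
- Against: A1 has ring A as a cross-conjugated dienone. It needs conjugate reduction of one alkene, carbonyl reduction and a 1,4-dehydration to reach the dienol, then oxidative demethylation next to an electron-rich dienol ester.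
- Comparison: the chosen route is longer to the skeleton, but each C–C bond-forming step belongs to a well-charted reaction class, the stereocentre is fixed in the second step, and ring A arrives at the right oxidation level.

Alternative 2: Ring D is cut in a retro-Moore sense to hydroxycyclobutenone A4, in which the four-membered ring already carries ring E. In the forward step A4 is heated, opens to an aryl-conjugated ketene, closes by a six-electron process onto the free ortho carbon, and air oxidises the hydroquinone to quinone A3.
- For: the positions of S and N are fixed by which carbonyl of the cyclobutenedione the aryl metal attacks. On ring E regiochemistry, the weakest point of the chosen route, this plan is clearly stronger.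
- Against: the thiazine-dioxide-fused cyclobutenedione is an unknown strained bicycle with an acidic N–H, and the aryl metal must be made on an arene that carries an ester and the bulky quaternary group.
- Against: closure can occur at two different ortho carbons, and the key step builds neither the quaternary carbon nor ring A nor ring B, so both fragment syntheses stay long.
- Comparison: the chosen plan makes ring C and the carbocycle of ring D in one step from short fragments and accepts one separation at the end, where a modest electronic bias points to the target isomer.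

Alternative 3: Two bonds of ring A are cut in a Diels–Alder sense with the arene already on the dienophile. In the forward step 2-arylacrolein A6 and diene 2 combine under a chiral oxazaborolidinium or trivalent chromium–salen Lewis acid to give cyclohexene A5, with ring A, its alkene and the quaternary centre formed at once; a formyl group stands in for the methyl group.
- For: it is convergent, attaches the aryl group to the quaternary carbon in the enantio-determining step and needs no hindered cyclotrimerisation. On convergence it is the stronger plan.
- Against: an α-aryl acrolein with an ortho ester is twisted, poorly activated and prone to polymerise, and facial control is less secure than with methacrolein.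
- Against: the formyl group must be reduced to methyl at a neopentyl, benzylic position beside an aryl ester. The one-carbon homologation of the carbinol carbon is still needed, now late on a valuable intermediate, and the quinone needs oxidative demethylation at the end.
- Comparison: the chosen route runs the same cycloaddition on methacrolein, so the methyl group is in place from the start and the homologation is done early on a small molecule.

Key step: step 14

Remark on the chemistry (assumption): the (R)-oxazaborolidinium catalyst of step 2 is taken to leave the Si face of the α-carbon of methacrolein open, as the formyl C–H···O model for 2-substituted acroleins predicts. If the opposite sense is found, the (S)-catalyst is used and nothing else changes.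

## Route

Step 1
Reactants: 1 (E)-2-methylbut-2-enal
Product: 2 (E)-tert-butyldimethyl[(2-methylbuta-1,3-dien-1-yl)oxy]silane
Conditions: TBSOTf, Et3N, Et2O, 0 °C to rt
Reagents that add atoms: tert-butyldimethylsilyl trifluoromethanesulfonate, CC(C)(C)[Si](C)(C)OS(=O)(=O)C(F)(F)F
Why: Silyl dienol ether formation: O-silylation gives an oxocarbenium ion that the amine deprotonates at the γ-methyl group; the s-trans ion leads to the (E)-enol ether needed for the cycloaddition.

Step 2
Reactants: 2 (E)-tert-butyldimethyl[(2-methylbuta-1,3-dien-1-yl)oxy]silane; 3 methacrolein
Product: 4 (1R,2S)-2-[(tert-butyldimethylsilyl)oxy]-1,3-dimethylcyclohex-3-ene-1-carbaldehyde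
Conditions: (R)-tetrahydro-1-(2-methylphenyl)-3,3-diphenyl-1H,3H-pyrrolo[1,2-c][1,3,2]oxazaborole·HNTf2 (20 mol %), CH2Cl2, −78 °C
Reagents that add atoms: none
Why: Catalytic asymmetric Diels–Alder reaction: the boron cation binds methacrolein s-trans, a phenyl group of the catalyst covers one face of the α-carbon and the diene adds to the open face, which sets the quaternary carbon as (1R); the silyloxy group directs the ortho regiochemistry and the endo rule places formyl cis to silyloxy, a centre that is removed in step 5.

Step 3
Reactants: 4 (1R,2S)-2-[(tert-butyldimethylsilyl)oxy]-1,3-dimethylcyclohex-3-ene-1-carbaldehyde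
Product: 5 tert-butyl{[(1S,6S)-6-ethynyl-2,6-dimethylcyclohex-2-en-1-yl]oxy}dimethylsilane
Conditions: dimethyl (1-diazo-2-oxopropyl)phosphonate, K2CO3, MeOH, 0 °C to rt
Reagents that add atoms: dimethyl (1-diazo-2-oxopropyl)phosphonate, CC(=O)C(=[N+]=[N-])P(=O)(OC)OC
Why: Ohira–Bestmann (Seyferth–Gilbert) homologation; the aldehyde has no α-hydrogen, so it can neither epimerise nor eliminate the β-silyloxy group, and the silyl ether blocks retro-aldol cleavage (the descriptor at the quaternary carbon changes only because the priorities change).

Step 4
Reactants: 5 tert-butyl{[(1S,6S)-6-ethynyl-2,6-dimethylcyclohex-2-en-1-yl]oxy}dimethylsilane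
Product: 6 (1S,6S)-6-ethynyl-2,6-dimethylcyclohex-2-en-1-ol
Conditions: Bu4NF, THF, rt to 45 °C
Reagents that add atoms: none
Why: Fluoride cleavage of a silyl ether; the terminal alkyne and the alkene are inert.

Step 5
Reactants: 6 (1S,6S)-6-ethynyl-2,6-dimethylcyclohex-2-en-1-ol
Product: 7 (S)-6-ethynyl-2,6-dimethylcyclohex-2-en-1-one
Conditions: Dess–Martin periodinane, CH2Cl2, 0 °C to rt
Reagents that add atoms: none
Why: Dess–Martin oxidation of a secondary allylic alcohol; the α'-carbon is quaternary, so the enone cannot racemise.

Step 6
Reactants: 7 (S)-6-ethynyl-2,6-dimethylcyclohex-2-en-1-one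
Product: 9 (S)-6-ethynyl-2,6-dimethylcyclohex-1-en-1-yl trifluoromethanesulfonate, via lithium enolate 8 (not isolated)
Conditions: LiBH(s-Bu)3, THF, −78 °C; then PhNTf2, −78 °C to rt
Reagents that add atoms: N-phenylbis(trifluoromethanesulfonimide), O=S(=O)(N(c1ccccc1)S(=O)(=O)C(F)(F)F)C(F)(F)F
Why: Conjugate reduction of a β-unsubstituted enone whose carbonyl is shielded by the quaternary carbon gives one enolate regiospecifically, and O-triflation traps it as the tetrasubstituted enol triflate; the hydride does not deprotonate the alkyne.

Step 7
Reactants: 9 (S)-6-ethynyl-2,6-dimethylcyclohex-1-en-1-yl trifluoromethanesulfonate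
Product: 10 methyl (S)-6-ethynyl-2,6-dimethylcyclohex-1-ene-1-carboxylate
Conditions: Pd(OAc)2 (5 mol %), Ph2P(CH2)3PPh2, CO (1 atm), MeOH, Et3N, DMF, 60 °C
Reagents that add atoms: carbon monoxide, [C-]#[O+]; methanol, CO
Why: Palladium-catalysed methoxycarbonylation of an enol triflate (oxidative addition, CO insertion, methanolysis), which tolerates hindered triflates; without copper the neopentyl-type terminal alkyne should not couple.

Step 8
Reactants: 10 methyl (S)-6-ethynyl-2,6-dimethylcyclohex-1-ene-1-carboxylate
Product: 11 [(S)-6-ethynyl-2,6-dimethylcyclohex-1-en-1-yl]methanol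
Conditions: i-Bu2AlH, CH2Cl2, −78 to 0 °C; Rochelle salt
Reagents that add atoms: none
Why: 1,2-Reduction of a conjugated ester to the allylic alcohol; the alkyne is not hydroaluminated at this temperature.

Step 9
Reactants: 11 [(S)-6-ethynyl-2,6-dimethylcyclohex-1-en-1-yl]methanol
Product: 12 tert-butyl{[(S)-6-ethynyl-2,6-dimethylcyclohex-1-en-1-yl]methoxy}dimethylsilane
Conditions: TBSCl, imidazole, DMF, rt
Reagents that add atoms: tert-butyldimethylsilyl chloride, CC(C)(C)[Si](C)(C)Cl
Why: Silylation of a primary alcohol; the ether blocks oxa-Michael addition to the ynoate made next and is removed with the other silyl groups in step 15.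

Step 10
Reactants: 12 tert-butyl{[(S)-6-ethynyl-2,6-dimethylcyclohex-1-en-1-yl]methoxy}dimethylsilane
Product: 14 2-(trimethylsilyl)ethyl 3-[(S)-2-{[(tert-butyldimethylsilyl)oxy]methyl}-1,3-dimethylcyclohex-2-en-1-yl]prop-2-ynoate, via lithium acetylide 13 (not isolated)
Conditions: n-BuLi, THF, −78 °C; then ClCO2CH2CH2SiMe3, −78 to 0 °C
Reagents that add atoms: 2-(trimethylsilyl)ethyl chloroformate, C[Si](C)(C)CCOC(=O)Cl
Why: Deprotonation of the terminal alkyne and C-acylation of the acetylide with a chloroformate gives the ynoate; no other acidic or electrophilic site is present.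

Step 11
Reactants: 15 2,5-dimethoxytetrahydrofuran
Product: 16 succinaldehyde
Conditions: H2O, 90 °C; extraction into CH2Cl2, used at once
Reagents that add atoms: water, O
Why: Hydrolysis of a cyclic bis-acetal; the dialdehyde is used fresh because it oligomerises on standing.

Step 12
Reactants: 16 succinaldehyde
Product: 17 octa-1,7-diyne-3,6-diol (meso and racemic forms)
Conditions: HC≡CMgBr (2.5 equiv), THF, 0 °C to rt
Reagents that add atoms: ethynylmagnesium bromide, C#C[Mg]Br
Why: Double Grignard addition to a dialdehyde; the diastereomer mixture is acceptable because both carbinol carbons become quinone carbonyls.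

Step 13
Reactants: 17 octa-1,7-diyne-3,6-diol
Product: 18 3,6-bis[(tert-butyldimethylsilyl)oxy]octa-1,7-diyne (diastereomer mixture)
Conditions: TBSCl, imidazole, DMF, rt
Reagents that add atoms: tert-butyldimethylsilyl chloride, CC(C)(C)[Si](C)(C)Cl
Why: Silylation of both propargylic alcohols prevents redox isomerisation at the metal and slows self-trimerisation of the diyne.

Step 14
Reactants: 14 2-(trimethylsilyl)ethyl 3-[(S)-2-{[(tert-butyldimethylsilyl)oxy]methyl}-1,3-dimethylcyclohex-2-en-1-yl]prop-2-ynoate; 18 3,6-bis[(tert-butyldimethylsilyl)oxy]octa-1,7-diyne
Product: 19 2-(trimethylsilyl)ethyl 5,8-bis[(tert-butyldimethylsilyl)oxy]-3-[(S)-2-{[(tert-butyldimethylsilyl)oxy]methyl}-1,3-dimethylcyclohex-2-en-1-yl]-5,6,7,8-tetrahydronaphthalene-2-carboxylate (diastereomer mixture at C5 and C8)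
Conditions: [Rh(cod)2]BF4 (10 mol %), rac-BINAP (10 mol %), H2 pre-activation then Ar; 18 (1.8 equiv) by syringe pump, (CH2Cl)2, 60 °C
Reagents that add atoms: none
Why: After hydrogenative removal of cyclooctadiene the cationic monovalent rhodium–BINAP fragment binds both alkynes of 18 and couples them oxidatively at their internal carbons to a rhodacyclopentadiene (trivalent rhodium), which closes the six-membered carbocycle; 14 then coordinates, inserts into a Rh–C bond, and reductive elimination closes the benzene ring and returns monovalent rhodium. The closest known reaction type is the cationic rhodium/bisphosphine cross-cyclotrimerisation of α,ω-diynes with propiolates and acetylenedicarboxylates. The carbocycle closes in the exo mode of the tethered oxidative coupling (both alkynes exocyclic to the new ring) and the benzene ring closes by insertion and C–C reductive elimination at the metal. No stereocentre is formed: the two carbinol carbons come from 18 as a mixture that converges at the quinone stage, and the quaternary carbon has no hydrogen and is a spectator. The step needs cross- over homo-trimerisation of the diyne, which is secured by keeping 18 at low stationary concentration while the electron-poor ynoate, which does not trimerise with itself, is present throughout. Insertion of the hindered ynoate is helped because both rhodium-bound carbons of the metallacycle are unsubstituted CH termini. Regiochemistry is not in question because 18 is constitutionally symmetric, so either insertion sense gives the same arene with the two hydrogens para. The formyl group of ring A is carried as its silyl-protected alcohol because a free 4-alkynal would be open to rhodium-catalysed hydroacylation or decarbonylation.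

Step 15
Reactants: 19 2-(trimethylsilyl)ethyl 5,8-bis[(tert-butyldimethylsilyl)oxy]-3-[(S)-2-{[(tert-butyldimethylsilyl)oxy]methyl}-1,3-dimethylcyclohex-2-en-1-yl]-5,6,7,8-tetrahydronaphthalene-2-carboxylate
Product: 20 5,8-dihydroxy-3-[(S)-2-(hydroxymethyl)-1,3-dimethylcyclohex-2-en-1-yl]-5,6,7,8-tetrahydronaphthalene-2-carboxylic acid (diastereomer mixture)
Conditions: Bu4NF (excess), THF, rt to 40 °C; buffered work-up (pH 4–5)
Reagents that add atoms: none
Why: Fluoride removes the three silyl ethers and fragments the 2-(trimethylsilyl)ethyl ester to the carboxylate, ethene and fluorosilane; the mild work-up avoids ionising the tertiary-allylic alcohol.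

Step 16
Reactants: 20 5,8-dihydroxy-3-[(S)-2-(hydroxymethyl)-1,3-dimethylcyclohex-2-en-1-yl]-5,6,7,8-tetrahydronaphthalene-2-carboxylic acid
Product: 23 3-[(S)-2-formyl-1,3-dimethylcyclohex-2-en-1-yl]-5,8-dioxo-5,8-dihydronaphthalene-2-carboxylic acid, via tetralindione acid 21 (not isolated), via naphthalenediol acid 22 (not isolated)
Conditions: Dess–Martin periodinane (excess), CH2Cl2–MeCN, rt
Reagents that add atoms: none
Why: Dess–Martin oxidation turns the two benzylic alcohols into the tetralin-1,4-dione and the allylic alcohol into the enal; the dione is the keto tautomer of a naphthalene-1,4-diol, enolisation is catalysed by the acetic acid set free, and further periodinane oxidises the hydroquinone irreversibly to the quinone, which pulls the tautomeric equilibrium.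

Step 17
Reactants: 23 3-[(S)-2-formyl-1,3-dimethylcyclohex-2-en-1-yl]-5,8-dioxo-5,8-dihydronaphthalene-2-carboxylic acid
Product: 25 (S)-naphthoquinone dienol lactone (seven-membered lactone between the carboxyl group and the dienol oxygen of ring A), via mixed trifluoroacetic anhydride 24 (not isolated)
Conditions: (CF3CO)2O, CH2Cl2, 0 °C to rt; then 2,6-lutidine, rt
Reagents that add atoms: none
Why: Dehydrative enol lactonisation of an oxo acid: the mixed anhydride acylates the aldehyde oxygen through a seven-membered transition state, and the acyloxy-stabilised allyl cation, tertiary at the methyl-bearing carbon, loses a ring proton under Zaitsev control to give the endocyclic diene. The acid present can re-protonate the diene terminus, so the more substituted isomer is also the thermodynamic one, and neither a nucleophilic amine nor HCl is present to add to the unsubstituted quinone.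

Step 18
Reactants: 25 (S)-naphthoquinone dienol lactone; 26 hypotaurine
Product: 29 CNP0348176.1, via sulfonyl hydroquinone 27 (not isolated), via sulfonyl quinone 28 (not isolated)
Conditions: Co(salen) (5 mol %), air, MeCN–EtOH–H2O, rt; chromatographic removal of the regioisomer
Reagents that add atoms: none
Why: Hypotaurine annulation of a quinone: the sulfinate adds in conjugate fashion through sulfur, O2 with the divalent cobalt catalyst re-oxidises the hydroquinone, the tethered amine closes the six-membered ring by a second conjugate addition and a second oxidation gives the aminoquinone. The sulfinate should prefer the quinone CH that is β to the more electron-poor carbonyl, the one para to the lactone carbonyl, which places sulfur as in the target; the bias is modest, so the regioisomer is expected as well.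

## Compound list

1 | (E)-2-methylbut-2-enal | C/C=C(\C)C=O | starting material
2 | (E)-tert-butyldimethyl[(2-methylbuta-1,3-dien-1-yl)oxy]silane | C=C/C(C)=C/O[Si](C)(C)C(C)(C)C | intermediate
3 | methacrolein | CC(=C)C=O | starting material
4 | (1R,2S)-2-[(tert-butyldimethylsilyl)oxy]-1,3-dimethylcyclohex-3-ene-1-carbaldehyde | C[C@@]1(C=O)CCC=C(C)[C@@H]1O[Si](C)(C)C(C)(C)C | intermediate
5 | tert-butyl{[(1S,6S)-6-ethynyl-2,6-dimethylcyclohex-2-en-1-yl]oxy}dimethylsilane | C[C@@]1(C#C)CCC=C(C)[C@@H]1O[Si](C)(C)C(C)(C)C | intermediate
6 | (1S,6S)-6-ethynyl-2,6-dimethylcyclohex-2-en-1-ol | C[C@@]1(C#C)CCC=C(C)[C@@H]1O | intermediate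
7 | (S)-6-ethynyl-2,6-dimethylcyclohex-2-en-1-one | C[C@@]1(C#C)CCC=C(C)C1=O | intermediate
8 | lithium (S)-6-ethynyl-2,6-dimethylcyclohex-1-en-1-olate | C[C@@]1(C#C)CCCC(C)=C1[O-].[Li+] | intermediate (not isolated)
9 | (S)-6-ethynyl-2,6-dimethylcyclohex-1-en-1-yl trifluoromethanesulfonate | C[C@@]1(C#C)CCCC(C)=C1OS(=O)(=O)C(F)(F)F | intermediate
10 | methyl (S)-6-ethynyl-2,6-dimethylcyclohex-1-ene-1-carboxylate | C[C@@]1(C#C)CCCC(C)=C1C(=O)OC | intermediate
11 | [(S)-6-ethynyl-2,6-dimethylcyclohex-1-en-1-yl]methanol | C[C@@]1(C#C)CCCC(C)=C1CO | intermediate
12 | tert-butyl{[(S)-6-ethynyl-2,6-dimethylcyclohex-1-en-1-yl]methoxy}dimethylsilane | C[C@@]1(C#C)CCCC(C)=C1CO[Si](C)(C)C(C)(C)C | intermediate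
13 | lithium acetylide of 12 | C[C@@]1(C#[C-])CCCC(C)=C1CO[Si](C)(C)C(C)(C)C.[Li+] | intermediate (not isolated)
14 | 2-(trimethylsilyl)ethyl 3-[(S)-2-{[(tert-butyldimethylsilyl)oxy]methyl}-1,3-dimethylcyclohex-2-en-1-yl]prop-2-ynoate | C[C@@]1(C#CC(=O)OCC[Si](C)(C)C)CCCC(C)=C1CO[Si](C)(C)C(C)(C)C | intermediate
15 | 2,5-dimethoxytetrahydrofuran (cis/trans mixture) | COC1CCC(OC)O1 | starting material
16 | succinaldehyde | O=CCCC=O | intermediate
17 | octa-1,7-diyne-3,6-diol (meso and racemic forms) | C#CC(O)CCC(O)C#C | intermediate
18 | 3,6-bis[(tert-butyldimethylsilyl)oxy]octa-1,7-diyne (diastereomer mixture) | C#CC(O[Si](C)(C)C(C)(C)C)CCC(O[Si](C)(C)C(C)(C)C)C#C | intermediate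
19 | 2-(trimethylsilyl)ethyl 5,8-bis[(tert-butyldimethylsilyl)oxy]-3-[(S)-2-{[(tert-butyldimethylsilyl)oxy]methyl}-1,3-dimethylcyclohex-2-en-1-yl]-5,6,7,8-tetrahydronaphthalene-2-carboxylate (mixture at C5 and C8) | C[C@@]1(c2cc3C(O[Si](C)(C)C(C)(C)C)CCC(O[Si](C)(C)C(C)(C)C)c3cc2C(=O)OCC[Si](C)(C)C)CCCC(C)=C1CO[Si](C)(C)C(C)(C)C | intermediate
20 | 5,8-dihydroxy-3-[(S)-2-(hydroxymethyl)-1,3-dimethylcyclohex-2-en-1-yl]-5,6,7,8-tetrahydronaphthalene-2-carboxylic acid (mixture at C5 and C8) | C[C@@]1(c2cc3C(O)CCC(O)c3cc2C(=O)O)CCCC(C)=C1CO | intermediate
21 | 3-[(S)-2-formyl-1,3-dimethylcyclohex-2-en-1-yl]-5,8-dioxo-5,6,7,8-tetrahydronaphthalene-2-carboxylic acid | C[C@@]1(c2cc3C(=O)CCC(=O)c3cc2C(=O)O)CCCC(C)=C1C=O | intermediate (not isolated)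
22 | 3-[(S)-2-formyl-1,3-dimethylcyclohex-2-en-1-yl]-5,8-dihydroxynaphthalene-2-carboxylic acid | C[C@@]1(c2cc3c(O)ccc(O)c3cc2C(=O)O)CCCC(C)=C1C=O | intermediate (not isolated)
23 | 3-[(S)-2-formyl-1,3-dimethylcyclohex-2-en-1-yl]-5,8-dioxo-5,8-dihydronaphthalene-2-carboxylic acid | C[C@@]1(c2cc3C(=O)C=CC(=O)c3cc2C(=O)O)CCCC(C)=C1C=O | intermediate
24 | mixed anhydride of 23 with trifluoroacetic acid | C[C@@]1(c2cc3C(=O)C=CC(=O)c3cc2C(=O)OC(=O)C(F)(F)F)CCCC(C)=C1C=O | intermediate (not isolated)
25 | (S)-naphthoquinone dienol lactone: 1,4-naphthoquinone whose C6 carboxyl is closed as a seven-membered lactone onto the exocyclic enol oxygen (O–CH=C) of the ring A diene attached at C7 through the quaternary carbon | CC1=CCC[C@]2(C)C1=COC(=O)c1cc3c(cc12)C(=O)C=CC3=O | intermediate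
26 | hypotaurine (2-aminoethanesulfinic acid) | NCCS(=O)O | starting material
27 | 2-[(2-aminoethyl)sulfonyl]hydroquinone of 25, sulfur on the carbon next to the C–OH that is para to the aryl carbon bearing the quaternary centre | CC1=CCC[C@]2(C)C1=COC(=O)c1cc3c(cc12)c(O)cc(c3O)S(=O)(=O)CCN | intermediate (not isolated)
28 | the corresponding 2-[(2-aminoethyl)sulfonyl]quinone | CC1=CCC[C@]2(C)C1=COC(=O)c1cc3c(cc12)C(=O)C=C(C3=O)S(=O)(=O)CCN | intermediate (not isolated)
29 | CNP0348176.1: lactone 25 with a 3,4-dihydro-2H-1,4-thiazine 1,1-dioxide fused at the quinone C=C bond, quaternary carbon (S) | CC1=CCC[C@]2(C)C1=COC(=O)c1cc3c(cc12)C(=O)C1=C(C3=O)S(=O)(=O)CCN1 | target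

## Step count and least certain steps

Total: 18 steps. Longest linear sequence: 15 steps (steps 1–10 and 14–18); the diyne branch has 3 steps (11–13).

Step 14 (key step). The hindered ynoate, with a quaternary propargylic carbon and a neighbouring silyloxymethyl group, may insert too slowly into the rhodacycle, so that self-oligomerisation of the diyne or catalyst deactivation takes over. The fallback builds ring C by cycloaddition and dehydrogenation, setting out from 14 and 18 and returning at 19. Palladium-catalysed reductive cyclisation of 18 (Pd2(dba)3, P(o-tol)3, AcOH, Et3SiH) gives the s-cis-locked diene 3,6-bis[(tert-butyldimethylsilyl)oxy]-1,2-dimethylidenecyclohexane F1. A thermal Diels–Alder reaction with 14 (toluene, 110–140 °C) gives the cyclohexa-1,4-diene F2, and DDQ aromatises it to 19.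

Step 17. Acylation of the aldehyde oxygen through a seven-membered transition state may be slow, so that intermolecular anhydride formation competes, and proton loss from the methyl group would give the exocyclic diene. The fallback reverses the order of the last two events, setting out from 23 and returning at 29. Hypotaurine 26 with Co(salen) and air converts 23 into the thiazine-fused quinone acid F3, whose aminoquinone tolerates amine bases. The lactone is then closed through the mixed anhydride (2,4,6-trichlorobenzoyl chloride, Et3N; then DMAP, toluene, 80 °C) to give 29.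

Step 18. Sulfinate addition may show poor regiocontrol, and the free amine in water may open the enol lactone by aminolysis or hydrolysis. The fallback separates the sulfur and nitrogen events, setting out from 25 and 26 and returning at 28. Boc protection of 26 (Boc2O, NaOH) gives sodium 2-[(tert-butoxycarbonyl)amino]ethanesulfinate F4. Its addition to 25 (AcOH, MeCN–H2O) gives the sulfonyl hydroquinone F5, which Ag2O oxidises to the sulfonyl quinone F6; the regioisomers are separated at this neutral stage. Trifluoroacetic acid then removes the carbamate to give 28, which closes and oxidises to 29 on neutralisation with NaHCO3 in air.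

Step 2. Facial selectivity may be insufficient, or the strong Lewis acid may desilylate the diene or divert it into a Mukaiyama-type addition. The fallback gives up catalytic induction, setting out from 2 and 3 and returning at 7. A thermal cycloaddition (toluene, 110 °C) gives the racemic aldehyde F7, and steps 3 to 5 carried out on the racemate give the racemic alkyne F8, the racemic alcohol F9 and the racemic enone F10. Preparative chromatography on a chiral stationary phase then delivers 7.

## Further compounds

F1 | step 14 | 3,6-bis[(tert-butyldimethylsilyl)oxy]-1,2-dimethylidenecyclohexane (diastereomer mixture) | C=C1C(O[Si](C)(C)C(C)(C)C)CCC(O[Si](C)(C)C(C)(C)C)C1=C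
F2 | step 14 | 2-(trimethylsilyl)ethyl 5,8-bis[(tert-butyldimethylsilyl)oxy]-3-[(S)-2-{[(tert-butyldimethylsilyl)oxy]methyl}-1,3-dimethylcyclohex-2-en-1-yl]-1,4,5,6,7,8-hexahydronaphthalene-2-carboxylate | C[C@@]1(C2=C(C(=O)OCC[Si](C)(C)C)CC3=C(C2)C(O[Si](C)(C)C(C)(C)C)CCC3O[Si](C)(C)C(C)(C)C)CCCC(C)=C1CO[Si](C)(C)C(C)(C)C
F3 | step 17 | ring-opened acid of the target: thiazine-dioxide-fused naphthoquinone bearing the carboxyl group and the (S)-2-formyl-1,3-dimethylcyclohex-2-en-1-yl group | C[C@@]1(c2cc3c(cc2C(=O)O)C(=O)C2=C(C3=O)NCCS2(=O)=O)CCCC(C)=C1C=O
F4 | step 18 | sodium 2-[(tert-butoxycarbonyl)amino]ethanesulfinate | CC(C)(C)OC(=O)NCCS(=O)[O-].[Na+]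
F5 | step 18 | N-Boc derivative of sulfonyl hydroquinone 27 | CC1=CCC[C@]2(C)C1=COC(=O)c1cc3c(cc12)c(O)cc(c3O)S(=O)(=O)CCNC(=O)OC(C)(C)C
F6 | step 18 | N-Boc derivative of sulfonyl quinone 28 | CC1=CCC[C@]2(C)C1=COC(=O)c1cc3c(cc12)C(=O)C=C(C3=O)S(=O)(=O)CCNC(=O)OC(C)(C)C
F7 | step 2 | racemic cis-2-[(tert-butyldimethylsilyl)oxy]-1,3-dimethylcyclohex-3-ene-1-carbaldehyde | CC1(C=O)CCC=C(C)C1O[Si](C)(C)C(C)(C)C
F8 | step 2 | racemic tert-butyl[(6-ethynyl-2,6-dimethylcyclohex-2-en-1-yl)oxy]dimethylsilane | CC1(C#C)CCC=C(C)C1O[Si](C)(C)C(C)(C)C
F9 | step 2 | racemic 6-ethynyl-2,6-dimethylcyclohex-2-en-1-ol | CC1(C#C)CCC=C(C)C1O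
F10 | step 2 | racemic 6-ethynyl-2,6-dimethylcyclohex-2-en-1-one | CC1(C#C)CCC=C(C)C1=O
A1 | alternative 1 | dimethoxynaphtho-fused seven-membered lactone spanning a 4-aryl-2,4-dimethylcyclohexa-2,5-dienone | CC1=C2COC(=O)c3cc4c(OC)ccc(OC)c4cc3[C@]2(C)C=CC1=O
A2 | alternative 1 | (3-hydroxy-2,6-dimethylphenyl)methyl 3-bromo-5,8-dimethoxynaphthalene-2-carboxylate | Cc1ccc(O)c(C)c1COC(=O)c1cc2c(OC)ccc(OC)c2cc1Br
A3 | alternative 2 | thiazine-dioxide-fused naphthoquinone bearing the tert-butyl ester and the ring A enal dimethyl acetal | COC(OC)C1=C(C)CCC[C@]1(c1cc2C(=O)C3=C(C(=O)c2cc1C(=O)OC(C)(C)C)S(=O)(=O)CCN3)C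
A4 | alternative 2 | tert-butyl 2-[(S)-2-(dimethoxymethyl)-1,3-dimethylcyclohex-2-en-1-yl]-4-(1-hydroxy-4-oxocyclobut-2-en-1-yl)benzoate with the thiazine dioxide fused at the cyclobutene C=C bond (N on the carbon next to the carbinol carbon) | COC(OC)C1=C(C)CCC[C@]1(c1cc(ccc1C(=O)OC(C)(C)C)C1(O)C(=O)C2=C1NCCS2(=O)=O)C
A5 | alternative 3 | 2-(trimethylsilyl)ethyl 3-[1-formyl-3-methyl-2-(tert-butyldimethylsilyloxy)cyclohex-3-en-1-yl]-5,8-dimethoxynaphthalene-2-carboxylate (formyl cis to silyloxy) | O=C[C@@]1(c2cc3c(OC)ccc(OC)c3cc2C(=O)OCC[Si](C)(C)C)CCC=C(C)[C@H]1O[Si](C)(C)C(C)(C)C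
A6 | alternative 3 | 2-(trimethylsilyl)ethyl 5,8-dimethoxy-3-(3-oxoprop-1-en-2-yl)naphthalene-2-carboxylate | C=C(C=O)c1cc2c(OC)ccc(OC)c2cc1C(=O)OCC[Si](C)(C)C
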